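**Strategy**

The plan rests on cutting the dihydropyranone ring (O1, C2–C6) across C5–C6 and O1–C2. Because its only stereocentre, C6, sits beside the unsaturated C1'–C2' unit, the ring can be read as the hetero-Diels–Alder adduct of (E)-1-methoxybuta-1,3-diene and an ynal whose C1'≡C2' triple bond is the masked Z-alkene. One chromium-catalysed cycloaddition closes the ring, forms both bonds and sets C6 under catalyst control; the acetal carbon C2 then needs a single oxidation. The ynal carries the C4'/C6' syn-diol as an acetonide and the C8' acetate, and is assembled from 3-phenylpropanal by two Brown allylations, iodocarbonate cyclisation and epoxide opening with a propargyl ether acetylide.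

Key step: step 15

Assumption: lactone atoms are O1, C2–C6 and the side chain is C1' (on C6) to C10' (benzylic CH2); the (1S,2R)-aminoindanol-derived antipode of the chromium catalyst is taken, by analogy with its sense on simple aldehydes, to deliver the diene to the Si face of the ynal (6S), and the mirror-image complex would be used if a trial run showed the opposite sense.

**Route**

Step 1
Reactants: 1 3-phenylpropanal
Product: 3 (3R)-1-phenylhex-5-en-3-ol, via borinate ester 2 (not isolated)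
Conditions: (−)-Ipc2BOMe, CH2=CHCH2MgBr, Et2O, 0 °C to rt; then 1, −78 °C; then NaOH, H2O2, rt
Reagents that add atoms: B-allyldiisopinocampheylborane made in the flask from (−)-Ipc2BOMe and CH2=CHCH2MgBr, C=CCB([C@@H]1C[C@@H]2C[C@H]([C@H]1C)C2(C)C)[C@@H]1C[C@@H]2C[C@H]([C@H]1C)C2(C)C
Why: Brown allylboration through a chair-like six-membered transition state, in which the isopinocampheyl groups derived from (+)-α-pinene direct allyl transfer to the Si face of the aldehyde and so set C8' as (R).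

Step 2
Reactants: 3 (3R)-1-phenylhex-5-en-3-ol
Product: 4 tert-butyldimethyl{[(3R)-1-phenylhex-5-en-3-yl]oxy}silane
Conditions: TBSCl, imidazole, DMF, rt
Reagents that add atoms: tert-butyldimethylsilyl chloride, CC(C)(C)[Si](C)(C)Cl
Why: Standard silylation of a secondary alcohol; the TBS ether should tolerate ozone, IBr, K2CO3/MeOH and the acetylide/BF3 step and later leave with fluoride without disturbing an acetonide.

Step 3
Reactants: 4 tert-butyldimethyl{[(3R)-1-phenylhex-5-en-3-yl]oxy}silane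
Product: 6 (3R)-3-[(tert-butyldimethylsilyl)oxy]-5-phenylpentanal, via secondary ozonide 5 (not isolated)
Conditions: O3, CH2Cl2, −78 °C; then PPh3, −78 °C to rt
Reagents that add atoms: ozone, [O-][O+]=O
Why: Ozonolysis of the terminal alkene with reductive work-up should give the β-silyloxy aldehyde without touching the stereocentre; the aldehyde would be used crude to avoid β-elimination.

Step 4
Reactants: 6 (3R)-3-[(tert-butyldimethylsilyl)oxy]-5-phenylpentanal
Product: 8 (4R,6R)-6-[(tert-butyldimethylsilyl)oxy]-8-phenyloct-1-en-4-ol, via borinate ester 7 (not isolated)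
Conditions: (+)-Ipc2BOMe, CH2=CHCH2MgBr, Et2O, 0 °C to rt; then 6, −78 °C; then NaOH, H2O2, rt
Reagents that add atoms: B-allyldiisopinocampheylborane made in the flask from (+)-Ipc2BOMe and CH2=CHCH2MgBr, C=CCB([C@H]1C[C@H]2C[C@@H]([C@@H]1C)C2(C)C)[C@H]1C[C@H]2C[C@@H]([C@@H]1C)C2(C)C
Why: Second Brown allylboration, now with the reagent from (−)-α-pinene, whose reagent control should override the weak bias of the β-silyloxy centre and deliver allyl to the Re face, setting C6' as (R), anti to C8'.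

Step 5
Reactants: 8 (4R,6R)-6-[(tert-butyldimethylsilyl)oxy]-8-phenyloct-1-en-4-ol
Product: 9 tert-butyl (4R,6R)-6-[(tert-butyldimethylsilyl)oxy]-8-phenyloct-1-en-4-yl carbonate
Conditions: Boc2O, DMAP, MeCN, rt
Reagents that add atoms: di-tert-butyl dicarbonate, CC(C)(C)OC(=O)OC(=O)OC(C)(C)C
Why: DMAP-catalysed acylation of the secondary alcohol gives the homoallylic tert-butyl carbonate needed for the iodocarbonate cyclisation.

Step 6
Reactants: 9 tert-butyl (4R,6R)-6-[(tert-butyldimethylsilyl)oxy]-8-phenyloct-1-en-4-yl carbonate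
Product: 10 (4R,6S)-4-{(2R)-2-[(tert-butyldimethylsilyl)oxy]-4-phenylbutyl}-6-(iodomethyl)-1,3-dioxan-2-one
Conditions: IBr, PhMe, −85 °C
Reagents that add atoms: iodine monobromide, IBr
Why: IBr-induced iodocarbonate cyclisation, in which the carbonate carbonyl oxygen opens the iodonium ion 6-exo through a chair-like transition state with both substituents equatorial, so the new C4'–O bond forms syn to C6' and the tert-butyl group is lost.

Step 7
Reactants: 10 (4R,6S)-4-{(2R)-2-[(tert-butyldimethylsilyl)oxy]-4-phenylbutyl}-6-(iodomethyl)-1,3-dioxan-2-one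
Product: 11 (2R,4R)-4-[(tert-butyldimethylsilyl)oxy]-1-[(2S)-oxiran-2-yl]-6-phenylhexan-2-ol
Conditions: K2CO3, MeOH, rt
Reagents that add atoms: none
Why: Carbonate methanolysis followed by intramolecular Williamson displacement of iodide by the C4' alkoxide should give the terminal epoxide with C4' unchanged, since the C4'–O bond is never broken.

Step 8
Reactants: 12 propargyl alcohol
Product: 13 1-methoxy-4-[(prop-2-yn-1-yloxy)methyl]benzene
Conditions: NaH, PMBCl, Bu4NI (cat.), THF/DMF, 0 °C to rt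
Reagents that add atoms: 4-methoxybenzyl chloride, COc1ccc(CCl)cc1
Why: Williamson etherification of the alkoxide; the alkyne C–H is far less acidic than the O–H and stays untouched.

Step 9
Reactants: 11 (2R,4R)-4-[(tert-butyldimethylsilyl)oxy]-1-[(2S)-oxiran-2-yl]-6-phenylhexan-2-ol, 13 1-methoxy-4-[(prop-2-yn-1-yloxy)methyl]benzene
Product: 15 (5R,7R,9R)-9-[(tert-butyldimethylsilyl)oxy]-1-[(4-methoxybenzyl)oxy]-11-phenylundec-2-yne-5,7-diol, via lithium acetylide 14 (not isolated)
Conditions: 13 (3 equiv), n-BuLi, THF, −78 °C; BF3·OEt2; then 11, −78 °C; aq. NH4Cl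
Reagents that add atoms: none
Why: Yamaguchi-type alkynylation, in which the BF3-activated epoxide is opened by SN2 attack of the acetylide at the unhindered terminal carbon C3', leaving C4' untouched while the excess acetylide absorbs the free C6' hydroxyl.

Step 10
Reactants: 15 (5R,7R,9R)-9-[(tert-butyldimethylsilyl)oxy]-1-[(4-methoxybenzyl)oxy]-11-phenylundec-2-yne-5,7-diol
Product: 16 tert-butyl{[(2R)-1-[(4R,6R)-6-{4-[(4-methoxybenzyl)oxy]but-2-yn-1-yl}-2,2-dimethyl-1,3-dioxan-4-yl]-4-phenylbutan-2-yl]oxy}dimethylsilane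
Conditions: Me2C(OMe)2, PPTS (cat.), CH2Cl2, rt
Reagents that add atoms: 2,2-dimethoxypropane, COC(C)(C)OC
Why: Acid-catalysed transacetalisation; the syn-1,3-diol should close to a chair 1,3-dioxane with both ring substituents equatorial, and TBS and PMB ethers are stable to PPTS.

Step 11
Reactants: 16 tert-butyl{[(2R)-1-[(4R,6R)-6-{4-[(4-methoxybenzyl)oxy]but-2-yn-1-yl}-2,2-dimethyl-1,3-dioxan-4-yl]-4-phenylbutan-2-yl]oxy}dimethylsilane
Product: 17 (2R)-1-[(4S,6R)-6-{4-[(4-methoxybenzyl)oxy]but-2-yn-1-yl}-2,2-dimethyl-1,3-dioxan-4-yl]-4-phenylbutan-2-ol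
Conditions: Bu4NF, THF, rt
Reagents that add atoms: none
Why: Fluoride-driven desilylation of the secondary TBS ether; acetonide, PMB ether and alkyne are inert, and the ring descriptor changes only because the priorities change.

Step 12
Reactants: 17 (2R)-1-[(4S,6R)-6-{4-[(4-methoxybenzyl)oxy]but-2-yn-1-yl}-2,2-dimethyl-1,3-dioxan-4-yl]-4-phenylbutan-2-ol
Product: 18 (2R)-1-[(4R,6R)-6-{4-[(4-methoxybenzyl)oxy]but-2-yn-1-yl}-2,2-dimethyl-1,3-dioxan-4-yl]-4-phenylbutan-2-yl acetate
Conditions: Ac2O, pyridine, DMAP (cat.), CH2Cl2, rt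
Reagents that add atoms: acetic anhydride, CC(=O)OC(C)=O
Why: DMAP-catalysed acetylation of the only free hydroxyl installs the C8' acetate of the target.

Step 13
Reactants: 18 (2R)-1-[(4R,6R)-6-{4-[(4-methoxybenzyl)oxy]but-2-yn-1-yl}-2,2-dimethyl-1,3-dioxan-4-yl]-4-phenylbutan-2-yl acetate
Product: 19 (2R)-1-[(4R,6R)-6-(4-hydroxybut-2-yn-1-yl)-2,2-dimethyl-1,3-dioxan-4-yl]-4-phenylbutan-2-yl acetate
Conditions: DDQ, CH2Cl2/pH 7 phosphate buffer, 0 °C to rt
Reagents that add atoms: none
Why: Oxidative PMB cleavage, in which DDQ removes hydride from the electron-rich benzylic position and water collapses the oxocarbenium ion to anisaldehyde and the free propargylic alcohol, the buffer protecting the acetonide.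

Step 14
Reactants: 19 (2R)-1-[(4R,6R)-6-(4-hydroxybut-2-yn-1-yl)-2,2-dimethyl-1,3-dioxan-4-yl]-4-phenylbutan-2-yl acetate
Product: 20 (2R)-1-[(4R,6R)-2,2-dimethyl-6-(4-oxobut-2-yn-1-yl)-1,3-dioxan-4-yl]-4-phenylbutan-2-yl acetate
Conditions: MnO2 (activated, excess), CH2Cl2, rt
Reagents that add atoms: none
Why: MnO2 oxidation of an activated propargylic primary alcohol should stop cleanly at the ynal under neutral conditions; the ynal would be filtered and used at once.

Step 15
Reactants: 20 (2R)-1-[(4R,6R)-2,2-dimethyl-6-(4-oxobut-2-yn-1-yl)-1,3-dioxan-4-yl]-4-phenylbutan-2-yl acetate, 21 (E)-1-methoxybuta-1,3-diene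
Product: 22 (2R)-1-[(4R,6R)-6-{3-[(2S,6R)-6-methoxy-3,6-dihydro-2H-pyran-2-yl]prop-2-yn-1-yl}-2,2-dimethyl-1,3-dioxan-4-yl]-4-phenylbutan-2-yl acetate
Conditions: (L)CrCl (C27H29ClCrNO2, trivalent chromium, 5 mol %), powdered 4 Å molecular sieves, 21 (3 equiv), t-BuOMe (minimal), rt
Reagents that add atoms: none
Why: Coordination of the ynal oxygen to the chromium centre (L is the dianion of the Schiff base from 3-(1-adamantyl)-2-hydroxy-5-methylbenzaldehyde and (1S,2R)-1-aminoindan-2-ol) lowers the carbonyl LUMO, and the diene engages it in a concerted but asynchronous [4+2] hetero-Diels–Alder cycloaddition, its CH2 terminus bonding to the aldehyde carbon (C5–C6) and its methoxy-bearing terminus to the carbonyl oxygen (O1–C2). The closest known reaction is the chromium Schiff base catalysed cycloaddition of 1-alkoxybutadienes with aldehydes, for which ynals are established partners. The six-membered ring (O1, C2–C6) is closed by this intermolecular cycloaddition, both ring bonds forming in the same event. C6 is set by the catalyst, which should expose the Si face of the bound aldehyde and give (6S), while C2 follows from the endo transition state that places the methoxy group cis to the alkynyl group. The step needs enantiofacial selectivity at the aldehyde carbon, which the ligand secures because the nearest substrate stereocentre (C4') is four atoms away, and chemoselectivity for C=O over C1'≡C2', which holds because only the coordinated carbonyl is activated. The acetonide and acetate are remote and inert under the neutral, sieve-dried conditions.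

Step 16
Reactants: 22 (2R)-1-[(4R,6R)-6-{3-[(2S,6R)-6-methoxy-3,6-dihydro-2H-pyran-2-yl]prop-2-yn-1-yl}-2,2-dimethyl-1,3-dioxan-4-yl]-4-phenylbutan-2-yl acetate
Product: 23 (2R)-1-[(4R,6R)-6-{(2Z)-3-[(2S,6R)-6-methoxy-3,6-dihydro-2H-pyran-2-yl]prop-2-en-1-yl}-2,2-dimethyl-1,3-dioxan-4-yl]-4-phenylbutan-2-yl acetate
Conditions: H2 (1 atm), Pd/CaCO3 poisoned with Pb(OAc)2 (Lindlar catalyst), quinoline, EtOAc, rt
Reagents that add atoms: none
Why: Lindlar semihydrogenation adds H2 syn on the poisoned palladium surface, so the alkyne should stop at the Z-alkene while the ring alkene and the allylic acetal are left alone.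

Step 17
Reactants: 23 (2R)-1-[(4R,6R)-6-{(2Z)-3-[(2S,6R)-6-methoxy-3,6-dihydro-2H-pyran-2-yl]prop-2-en-1-yl}-2,2-dimethyl-1,3-dioxan-4-yl]-4-phenylbutan-2-yl acetate
Product: 24 (2R)-1-[(4R,6R)-6-{(2Z)-3-[(2S)-6-hydroxy-3,6-dihydro-2H-pyran-2-yl]prop-2-en-1-yl}-2,2-dimethyl-1,3-dioxan-4-yl]-4-phenylbutan-2-yl acetate (anomer mixture)
Conditions: PPTS (cat.), acetone/H2O, rt
Reagents that add atoms: water, O
Why: Mild acid hydrolysis of the allylic anomeric methyl acetal through its stabilised oxocarbenium ion; the acetonide should be held in place by the large excess of acetone and the weak acid.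

Step 18
Reactants: 24 (2R)-1-[(4R,6R)-6-{(2Z)-3-[(2S)-6-hydroxy-3,6-dihydro-2H-pyran-2-yl]prop-2-en-1-yl}-2,2-dimethyl-1,3-dioxan-4-yl]-4-phenylbutan-2-yl acetate
Product: 25 (2R)-1-[(4R,6R)-2,2-dimethyl-6-{(2Z)-3-[(2S)-6-oxo-3,6-dihydro-2H-pyran-2-yl]prop-2-en-1-yl}-1,3-dioxan-4-yl]-4-phenylbutan-2-yl acetate
Conditions: MnO2, CH2Cl2, rt
Reagents that add atoms: none
Why: MnO2 oxidation of the allylic lactol to the α,β-unsaturated δ-lactone; the C2 stereocentre disappears, so only C6 from the cycloaddition remains in the ring.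

Step 19
Reactants: 25 (2R)-1-[(4R,6R)-2,2-dimethyl-6-{(2Z)-3-[(2S)-6-oxo-3,6-dihydro-2H-pyran-2-yl]prop-2-en-1-yl}-1,3-dioxan-4-yl]-4-phenylbutan-2-yl acetate
Product: 26 (6S)-6-[(1Z,4R,6R,8R)-8-acetoxy-4,6-dihydroxy-10-phenyldec-1-en-1-yl]-5,6-dihydro-2H-pyran-2-one
Conditions: AcOH/H2O (4:1), rt
Reagents that add atoms: none
Why: Acid-catalysed hydrolysis of the isopropylidene acetal in aqueous acetic acid, a medium that is non-basic and weakly acidic and so should spare the acetate (no 1,3-migration), the lactone and the allylic C6–O bond.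

**Compound list**

1 | 3-phenylpropanal | O=CCCc1ccccc1 | starting material
2 | (3R)-1-phenylhex-5-en-3-yl diisopinocampheylborinate (isopinocampheyl groups from (+)-α-pinene) | O([C@H](CCc1ccccc1)CC=C)B([C@@H]1C[C@@H]2C[C@H]([C@H]1C)C2(C)C)[C@@H]1C[C@@H]2C[C@H]([C@H]1C)C2(C)C | intermediate
3 | (3R)-1-phenylhex-5-en-3-ol | O[C@H](CCc1ccccc1)CC=C | intermediate
4 | tert-butyldimethyl{[(3R)-1-phenylhex-5-en-3-yl]oxy}silane | CC(C)(C)[Si](C)(C)O[C@H](CCc1ccccc1)CC=C | intermediate
5 | 3-{(2R)-2-[(tert-butyldimethylsilyl)oxy]-4-phenylbutyl}-1,2,4-trioxolane (secondary ozonide, mixture at the ring carbon) | CC(C)(C)[Si](C)(C)O[C@H](CCc1ccccc1)CC1OCOO1 | intermediate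
6 | (3R)-3-[(tert-butyldimethylsilyl)oxy]-5-phenylpentanal | CC(C)(C)[Si](C)(C)O[C@H](CCc1ccccc1)CC=O | intermediate
7 | (4R,6R)-6-[(tert-butyldimethylsilyl)oxy]-8-phenyloct-1-en-4-yl diisopinocampheylborinate (isopinocampheyl groups from (−)-α-pinene) | CC(C)(C)[Si](C)(C)O[C@H](CCc1ccccc1)C[C@@H](CC=C)OB([C@H]1C[C@H]2C[C@@H]([C@@H]1C)C2(C)C)[C@H]1C[C@H]2C[C@@H]([C@@H]1C)C2(C)C | intermediate
8 | (4R,6R)-6-[(tert-butyldimethylsilyl)oxy]-8-phenyloct-1-en-4-ol | CC(C)(C)[Si](C)(C)O[C@H](CCc1ccccc1)C[C@H](O)CC=C | intermediate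
9 | tert-butyl (4R,6R)-6-[(tert-butyldimethylsilyl)oxy]-8-phenyloct-1-en-4-yl carbonate | CC(C)(C)[Si](C)(C)O[C@H](CCc1ccccc1)C[C@H](OC(=O)OC(C)(C)C)CC=C | intermediate
10 | (4R,6S)-4-{(2R)-2-[(tert-butyldimethylsilyl)oxy]-4-phenylbutyl}-6-(iodomethyl)-1,3-dioxan-2-one (cis ring substituents) | CC(C)(C)[Si](C)(C)O[C@H](CCc1ccccc1)C[C@H]1C[C@@H](CI)OC(=O)O1 | intermediate
11 | (2R,4R)-4-[(tert-butyldimethylsilyl)oxy]-1-[(2S)-oxiran-2-yl]-6-phenylhexan-2-ol | CC(C)(C)[Si](C)(C)O[C@H](CCc1ccccc1)C[C@H](O)C[C@H]1CO1 | intermediate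
12 | propargyl alcohol (prop-2-yn-1-ol) | C#CCO | starting material
13 | 1-methoxy-4-[(prop-2-yn-1-yloxy)methyl]benzene (PMB propargyl ether) | C#CCOCc1ccc(OC)cc1 | intermediate
14 | lithium acetylide of 13 | [Li]C#CCOCc1ccc(OC)cc1 | intermediate
15 | (5R,7R,9R)-9-[(tert-butyldimethylsilyl)oxy]-1-[(4-methoxybenzyl)oxy]-11-phenylundec-2-yne-5,7-diol | CC(C)(C)[Si](C)(C)O[C@H](CCc1ccccc1)C[C@H](O)C[C@H](O)CC#CCOCc1ccc(OC)cc1 | intermediate
16 | tert-butyl{[(2R)-1-[(4R,6R)-6-{4-[(4-methoxybenzyl)oxy]but-2-yn-1-yl}-2,2-dimethyl-1,3-dioxan-4-yl]-4-phenylbutan-2-yl]oxy}dimethylsilane | CC(C)(C)[Si](C)(C)O[C@H](CCc1ccccc1)C[C@H]1C[C@@H](CC#CCOCc2ccc(OC)cc2)OC(C)(C)O1 | intermediate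
17 | (2R)-1-[(4S,6R)-6-{4-[(4-methoxybenzyl)oxy]but-2-yn-1-yl}-2,2-dimethyl-1,3-dioxan-4-yl]-4-phenylbutan-2-ol | O[C@H](CCc1ccccc1)C[C@H]1C[C@@H](CC#CCOCc2ccc(OC)cc2)OC(C)(C)O1 | intermediate
18 | (2R)-1-[(4R,6R)-6-{4-[(4-methoxybenzyl)oxy]but-2-yn-1-yl}-2,2-dimethyl-1,3-dioxan-4-yl]-4-phenylbutan-2-yl acetate | CC(=O)O[C@H](CCc1ccccc1)C[C@H]1C[C@@H](CC#CCOCc2ccc(OC)cc2)OC(C)(C)O1 | intermediate
19 | (2R)-1-[(4R,6R)-6-(4-hydroxybut-2-yn-1-yl)-2,2-dimethyl-1,3-dioxan-4-yl]-4-phenylbutan-2-yl acetate | CC(=O)O[C@H](CCc1ccccc1)C[C@H]1C[C@@H](CC#CCO)OC(C)(C)O1 | intermediate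
20 | (2R)-1-[(4R,6R)-2,2-dimethyl-6-(4-oxobut-2-yn-1-yl)-1,3-dioxan-4-yl]-4-phenylbutan-2-yl acetate (ynal) | CC(=O)O[C@H](CCc1ccccc1)C[C@H]1C[C@@H](CC#CC=O)OC(C)(C)O1 | intermediate
21 | (E)-1-methoxybuta-1,3-diene | CO/C=C/C=C | starting material
22 | (2R)-1-[(4R,6R)-6-{3-[(2S,6R)-6-methoxy-3,6-dihydro-2H-pyran-2-yl]prop-2-yn-1-yl}-2,2-dimethyl-1,3-dioxan-4-yl]-4-phenylbutan-2-yl acetate (cis adduct) | CC(=O)O[C@H](CCc1ccccc1)C[C@H]1C[C@@H](CC#C[C@@H]2CC=C[C@H](OC)O2)OC(C)(C)O1 | intermediate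
23 | (2R)-1-[(4R,6R)-6-{(2Z)-3-[(2S,6R)-6-methoxy-3,6-dihydro-2H-pyran-2-yl]prop-2-en-1-yl}-2,2-dimethyl-1,3-dioxan-4-yl]-4-phenylbutan-2-yl acetate | CC(=O)O[C@H](CCc1ccccc1)C[C@H]1C[C@@H](C/C=C\[C@@H]2CC=C[C@H](OC)O2)OC(C)(C)O1 | intermediate
24 | (2R)-1-[(4R,6R)-6-{(2Z)-3-[(2S)-6-hydroxy-3,6-dihydro-2H-pyran-2-yl]prop-2-en-1-yl}-2,2-dimethyl-1,3-dioxan-4-yl]-4-phenylbutan-2-yl acetate (lactol, anomer mixture) | CC(=O)O[C@H](CCc1ccccc1)C[C@H]1C[C@@H](C/C=C\[C@@H]2CC=CC(O)O2)OC(C)(C)O1 | intermediate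
25 | (2R)-1-[(4R,6R)-2,2-dimethyl-6-{(2Z)-3-[(2S)-6-oxo-3,6-dihydro-2H-pyran-2-yl]prop-2-en-1-yl}-1,3-dioxan-4-yl]-4-phenylbutan-2-yl acetate | CC(=O)O[C@H](CCc1ccccc1)C[C@H]1C[C@@H](C/C=C\[C@@H]2CC=CC(=O)O2)OC(C)(C)O1 | intermediate
26 | (6S)-6-[(1Z,4R,6R,8R)-8-acetoxy-4,6-dihydroxy-10-phenyldec-1-en-1-yl]-5,6-dihydro-2H-pyran-2-one | CC(=O)O[C@H](CCc1ccccc1)C[C@H](O)C[C@H](O)C/C=C\[C@@H]1CC=CC(=O)O1 | target

**Step count**

Total: 19 steps. Longest linear sequence: 18 steps (1 to 26 through steps 1–7 and 9–19); step 8 is a one-step side branch.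

**Steps most likely to fail, with fallbacks**

Step 15. The cycloaddition may suffer from insufficient facial discrimination at the ynal carbonyl, or the ynal or the diene may oligomerise on the Lewis acid before they combine. The fallback builds the ring by allylation, acryloylation and ring-closing metathesis and sets out from ynal 20. Allylboration with the reagent from (−)-Ipc2BOMe and CH2=CHCH2MgBr (Et2O, −78 °C, ethanolamine work-up so that the acetate survives) should give, by Si-face attack as in step 1, the (S)-propargylic homoallylic alcohol F1. Lindlar semihydrogenation (H2, Pd/CaCO3 poisoned with Pb(OAc)2, quinoline) would give the Z-allylic alcohol F2, and acryloyl chloride with Et3N in CH2Cl2 at 0 °C the acrylate F3. Ring-closing metathesis with the second-generation Grubbs catalyst, RuCl2(=CHPh)(PCy3)(H2IMes), in CH2Cl2 at reflux should then engage the terminal alkene and the acrylate and close the lactone. The fallback comes back to the route at 25, so steps 16–18 are not needed.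

Step 9. The epoxide opening may stall because the free C6' hydroxyl quenches acetylide and ties up BF3, leaving the activated epoxide to decompose. The fallback sets out from 11 and masks the hydroxyl first: TESCl and imidazole in CH2Cl2 should give the triethylsilyl ether F4, which would be opened with 14 and BF3·OEt2 in THF at −78 °C to the homopropargylic alcohol F5. PPTS in MeOH at 0 °C should then remove the triethylsilyl group while the secondary TBS ether stays, coming back to the route at 15.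

Step 17. The hydrolysis may erode the material through partial loss of the acetonide or through Z-to-E isomerisation of the ring-opened hydroxy enal form of the lactol. The fallback sets out from 23 and avoids the lactol altogether: direct oxidation of the allylic methyl acetal with pyridinium chlorochromate, (C5H5NH)[CrO3Cl], in CH2Cl2 at rt should give the lactone in one operation, coming back to the route at 25.

**Further compounds**

F1 | step 15 | (2R)-1-[(4R,6R)-6-[(4S)-4-hydroxyhept-6-en-2-yn-1-yl]-2,2-dimethyl-1,3-dioxan-4-yl]-4-phenylbutan-2-yl acetate | CC(=O)O[C@H](CCc1ccccc1)C[C@H]1C[C@@H](CC#C[C@@H](O)CC=C)OC(C)(C)O1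
F2 | step 15 | (2R)-1-[(4R,6R)-6-[(2Z,4S)-4-hydroxyhepta-2,6-dien-1-yl]-2,2-dimethyl-1,3-dioxan-4-yl]-4-phenylbutan-2-yl acetate | CC(=O)O[C@H](CCc1ccccc1)C[C@H]1C[C@@H](C/C=C\[C@@H](O)CC=C)OC(C)(C)O1
F3 | step 15 | (4S,5Z)-7-{(4R,6R)-6-[(2R)-2-acetoxy-4-phenylbutyl]-2,2-dimethyl-1,3-dioxan-4-yl}hepta-1,5-dien-4-yl prop-2-enoate | CC(=O)O[C@H](CCc1ccccc1)C[C@H]1C[C@@H](C/C=C\[C@@H](OC(=O)C=C)CC=C)OC(C)(C)O1
F4 | step 9 | tert-butyldimethyl{[(3R,5R)-6-[(2S)-oxiran-2-yl]-1-phenyl-5-[(triethylsilyl)oxy]hexan-3-yl]oxy}silane | CC(C)(C)[Si](C)(C)O[C@H](CCc1ccccc1)C[C@H](O[Si](CC)(CC)CC)C[C@H]1CO1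
F5 | step 9 | (5R,7R,9R)-9-[(tert-butyldimethylsilyl)oxy]-1-[(4-methoxybenzyl)oxy]-11-phenyl-7-[(triethylsilyl)oxy]undec-2-yn-5-ol | CC(C)(C)[Si](C)(C)O[C@H](CCc1ccccc1)C[C@H](O[Si](CC)(CC)CC)C[C@H](O)CC#CCOCc1ccc(OC)cc1
F0 | step 17 | none | none
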